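**Retrosynthetic overview**
- The C6 acetate goes on last; the 1,2-dioxane is closed before it by C10–O bond formation, a C7 hydroperoxide capturing a C10 allyl cation (silver-assisted). The hydroperoxide comes from perhydrolysis, with inversion at C7, of a (6S,7R) cis-epoxide.
- The 14-membered carbocycle is closed at C10–C11 by Nozaki–Hiyama–Kishi reaction of a Z-iodoalkene with an aldehyde; the C10 configuration formed there is irrelevant.
- The cis-α-methylene-γ-lactone and the C1–C14 bond come from a chiral phosphoric acid-catalysed 2-(methoxycarbonyl)allylboration of an epoxy enal (the new step).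
- The epoxy enal comes from a propyne carbocupration/enone three-component coupling (Z-olefin), Horner–Wadsworth–Emmons olefination and Shi epoxidation (first stereocentres). The allylboronate comes from a Stork–Zhao Z-iodoalkene, vinylalumination and SN2′ borylation.
- Ring order: oxirane, then γ-lactone, then 14-membered carbocycle, then 1,2-dioxane (the oxirane is consumed).

Assumption: ring carbons are numbered C1 (lactone O–CH) round to C14 (lactone CH), which makes the target (1S,6S,7S,10S,14S) with 2E and 11Z olefins; 1, 12, the Weinreb phosphonate, (R)-TRIP and the L-fructose-derived Shi ketone are taken as purchasable.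

**Route**

Step 1
Reactants: 1 (3-bromopropoxy)(tert-butyl)dimethylsilane; 2 propyne; 3 methyl vinyl ketone
Product: 8 (Z)-9-[(tert-butyldimethylsilyl)oxy]-6-methylnon-5-en-2-one, via Grignard reagent 4 (not isolated), via alkylcopper 5 (not isolated), via alkenylcopper 6 (not isolated), via silyl enol ether 7 (not isolated)
Conditions: Mg, Et2O, reflux; CuBr·SMe2, Et2O/Me2S, −45 °C; 2, −25 °C; 3, Me3SiCl, −78 → −30 °C; aq. NH4Cl then 1 M HCl
Reagents that add atoms: none
Why: Normant carbocupration of propyne is a syn addition that puts the alkyl chain and copper cis, and the Me3SiCl-accelerated conjugate addition of the alkenylcopper to the enone goes with retention, so the Z trisubstituted olefin (C5 cis to C8) is fixed; no stereocentre is formed.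

Step 2
Reactants: 8 (Z)-9-[(tert-butyldimethylsilyl)oxy]-6-methylnon-5-en-2-one
Product: 9 (2E,6Z)-10-[(tert-butyldimethylsilyl)oxy]-N-methoxy-N,3,7-trimethyldeca-2,6-dienamide
Conditions: (EtO)2P(O)CH2C(O)N(OMe)Me, NaH, THF, 0 → 50 °C; 2Z isomer removed by chromatography
Reagents that add atoms: diethyl [2-(methoxy(methyl)amino)-2-oxoethyl]phosphonate, CCOP(=O)(CC(=O)N(C)OC)OCC
Why: Horner–Wadsworth–Emmons olefination of the methyl ketone with a stabilised phosphonate gives mainly the 2E amide (about 5:1 expected), and the Weinreb amide is the latent C1 aldehyde.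

Step 3
Reactants: 9 (2E,6Z)-10-[(tert-butyldimethylsilyl)oxy]-N-methoxy-N,3,7-trimethyldeca-2,6-dienamide
Product: 10 (2E)-5-[(2S,3R)-3-{3-[(tert-butyldimethylsilyl)oxy]propyl}-3-methyloxiran-2-yl]-N-methoxy-N,3-dimethylpent-2-enamide
Conditions: 1,2:4,5-di-O-isopropylidene-β-L-erythro-2,3-hexodiulo-2,6-pyranose (L-fructose-derived Shi ketone, 30 mol %), KHSO5 (as 2KHSO5·KHSO4·K2SO4), K2CO3, Bu4NHSO4, MeCN/CH2(OMe)2/aq. Na2B4O7 buffer (pH 10.5), 0 °C
Reagents that add atoms: potassium peroxymonosulfate KHSO5, [K+].[O-]S(=O)(=O)OO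
Why: Shi epoxidation: the chiral dioxirane transfers oxygen through a spiro transition state with the olefinic hydrogen facing the spiro ketal, so the L-series ketone gives the (6S,7R) cis-epoxide (the first two stereocentres), while the electron-poor enamide olefin is untouched.

Step 4
Reactants: 10 (2E)-5-[(2S,3R)-3-{3-[(tert-butyldimethylsilyl)oxy]propyl}-3-methyloxiran-2-yl]-N-methoxy-N,3-dimethylpent-2-enamide
Product: 11 (2E)-5-[(2S,3R)-3-{3-[(tert-butyldimethylsilyl)oxy]propyl}-3-methyloxiran-2-yl]-3-methylpent-2-enal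
Conditions: i-Bu2AlH, THF, −78 °C; aq. KNaC4H4O6
Reagents that add atoms: none
Why: Weinreb amide reduction stops at the chelated tetrahedral aluminate, which releases the enal on work-up; epoxide and silyl ether are inert at −78 °C.

Step 5
Reactants: 12 3-[(tert-butyldimethylsilyl)oxy]propanal
Product: 13 tert-butyl{[(3Z)-4-iodopent-3-en-1-yl]oxy}dimethylsilane
Conditions: [Ph3PEt]I, n-BuLi, THF, rt; I2, −78 °C; NaN(SiMe3)2, −78 °C; then 12, −78 → −20 °C
Reagents that add atoms: ethyltriphenylphosphonium iodide, CC[P+](c1ccccc1)(c1ccccc1)c1ccccc1.[I-]; iodine, II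
Why: Stork–Zhao olefination: the α-iodo ylide gives the Z iodoalkene (iodine cis to the chain, typically at least 10:1) through the kinetically favoured cis-oxaphosphetane.

Step 6
Reactants: 13 tert-butyl{[(3Z)-4-iodopent-3-en-1-yl]oxy}dimethylsilane
Product: 14 (3Z)-4-iodopent-3-en-1-ol
Conditions: camphorsulfonic acid (10 mol %), MeOH, 0 °C → rt
Reagents that add atoms: none
Why: Acid-catalysed methanolysis of the primary silyl ether; the iodoalkene is inert.

Step 7
Reactants: 14 (3Z)-4-iodopent-3-en-1-ol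
Product: 15 (3Z)-4-iodopent-3-enal
Conditions: Dess–Martin periodinane, pyridine, CH2Cl2, 0 °C; used crude at once
Reagents that add atoms: none
Why: Dess–Martin oxidation under buffered, non-basic conditions gives the β,γ-unsaturated aldehyde without conjugation or Z/E isomerisation.

Step 8
Reactants: 15 (3Z)-4-iodopent-3-enal; 16 methyl propiolate
Product: 19 methyl (5Z)-3-(acetyloxy)-6-iodo-2-methylidenehept-5-enoate (racemic), via vinylalane 17 (not isolated), via aluminium alkoxide 18 (not isolated)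
Conditions: 16, i-Bu2AlH, N-methylmorpholine N-oxide, THF, 0 °C; 15, 0 °C → rt; then Ac2O, pyridine, DMAP, 0 °C
Reagents that add atoms: acetic anhydride, CC(=O)OC(C)=O
Why: Vinylalumination: hydroalumination of the propiolate gives the α-alumino acrylate, which adds to the aldehyde as a non-basic Morita–Baylis–Hillman surrogate, and the aluminium alkoxide is acetylated in the flask; the racemic carbinol centre is erased in step 9.

Step 9
Reactants: 19 methyl (5Z)-3-(acetyloxy)-6-iodo-2-methylidenehept-5-enoate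
Product: 20 methyl (2E,5Z)-6-iodo-2-[(4,4,5,5-tetramethyl-1,3,2-dioxaborolan-2-yl)methyl]hepta-2,5-dienoate
Conditions: B2pin2, CuCl (10 mol %), KOAc, DMF, rt
Reagents that add atoms: bis(pinacolato)diboron, CC1(C)OB(OC1(C)C)B1OC(C)(C)C(C)(C)O1
Why: Copper-catalysed SN2′ borylation of the Morita–Baylis–Hillman acetate gives the favoured enoate with CH2B cis to the C13 chain (2E), the geometry a syn allylboration needs; the iodoalkene does not react at room temperature.

Step 10
Reactants: 11 (2E)-5-[(2S,3R)-3-{3-[(tert-butyldimethylsilyl)oxy]propyl}-3-methyloxiran-2-yl]-3-methylpent-2-enal; 20 methyl (2E,5Z)-6-iodo-2-[(4,4,5,5-tetramethyl-1,3,2-dioxaborolan-2-yl)methyl]hepta-2,5-dienoate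
Product: 23 (4S,5S)-5-{(1E)-4-[(2S,3R)-3-(3-hydroxypropyl)-3-methyloxiran-2-yl]-2-methylbut-1-en-1-yl}-4-[(2Z)-3-iodobut-2-en-1-yl]-3-methylideneoxolan-2-one, via homoallyl borate 21 (not isolated), via silyl lactone 22 (not isolated)
Conditions: (R)-3,3′-bis(2,4,6-triisopropylphenyl)-1,1′-binaphthyl-2,2′-diyl hydrogen phosphate ((R)-TRIP, 10 mol %), 4 Å molecular sieves, toluene, −20 °C → rt; then Bu4NF, AcOH, THF, rt
Reagents that add atoms: none
Why: Proposed new method: chiral phosphoric acid-catalysed enantioselective 2-(alkoxycarbonyl)crotyl-type boration of an enal, in which the acid hydrogen-bonds to a pinacol oxygen and to the formyl C–H so that the electron-poor boronate reacts through a closed chair transition state; the C13 substituent cis to CH2B gives the syn adduct (cis-lactone after the borate closes onto the methyl ester) and the (R)-catalyst, by analogy with simple allylborations, exposes the Re face of the aldehyde, setting C1 (S) and C14 (S), after which fluoride removes the silyl ether; the closest known reaction types are chiral phosphoric acid-catalysed allyl- and crotylboration of aldehydes with simple pinacol boronates and achiral acid-accelerated racemic 2-(alkoxycarbonyl)allylboration–lactonisation, which have not been shown together for γ-substituted 2-ester allylboronates.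

Step 11
Reactants: 23 (4S,5S)-5-{(1E)-4-[(2S,3R)-3-(3-hydroxypropyl)-3-methyloxiran-2-yl]-2-methylbut-1-en-1-yl}-4-[(2Z)-3-iodobut-2-en-1-yl]-3-methylideneoxolan-2-one
Product: 24 (4S,5S)-4-[(2Z)-3-iodobut-2-en-1-yl]-5-{(1E)-2-methyl-4-[(2S,3R)-3-methyl-3-(3-oxopropyl)oxiran-2-yl]but-1-en-1-yl}-3-methylideneoxolan-2-one
Conditions: Dess–Martin periodinane, pyridine, CH2Cl2, 0 °C
Reagents that add atoms: none
Why: Dess–Martin oxidation under buffered neutral conditions keeps the 4,5-epoxy alcohol from cyclising to a tetrahydrofuran before it is oxidised.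

Step 12
Reactants: 24 (4S,5S)-4-[(2Z)-3-iodobut-2-en-1-yl]-5-{(1E)-2-methyl-4-[(2S,3R)-3-methyl-3-(3-oxopropyl)oxiran-2-yl]but-1-en-1-yl}-3-methylideneoxolan-2-one
Product: 25 macrocyclic (1S,6S,7R,14S)-6,7-epoxy-10-hydroxy lactone (2E,11Z; both C10 epimers)
Conditions: CrCl2 (12 equiv), NiCl2 (0.1 equiv), degassed DMSO/THF, rt, 2 mM, slow addition
Reagents that add atoms: none
Why: Nozaki–Hiyama–Kishi macrocyclisation: zerovalent nickel inserts into the C–I bond, the alkenyl group passes to trivalent chromium with retention of the Z geometry and adds only to the aldehyde, closing the 14-membered ring; both C10 epimers are carried on because this centre is re-set in step 15.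

Step 13
Reactants: 25 macrocyclic (1S,6S,7R,14S)-6,7-epoxy-10-hydroxy lactone
Product: 26 macrocyclic (1S,6S,7R,14S)-10-chloro-6,7-epoxy lactone (2E,11Z; both C10 epimers)
Conditions: N-chlorosuccinimide, Me2S, CH2Cl2, −25 → 0 °C
Reagents that add atoms: N-chlorosuccinimide, O=C1CCC(=O)N1Cl
Why: Corey–Kim chlorination displaces the alkoxysulfonium salt with chloride under neutral conditions that spare epoxide and lactone, and removes the hydroxyl that would otherwise attack the epoxide; the C10 epimer ratio does not matter.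

Step 14
Reactants: 26 macrocyclic (1S,6S,7R,14S)-10-chloro-6,7-epoxy lactone
Product: 27 macrocyclic (1S,6S,7S,14S)-10-chloro-7-hydroperoxy-6-hydroxy lactone (2E,11Z; both C10 epimers)
Conditions: H2O2 (anhydrous, in Et2O), H3PMo12O40 (5 mol %), Et2O, 0 °C → rt
Reagents that add atoms: hydrogen peroxide, OO
Why: Acid-catalysed perhydrolysis of the trisubstituted epoxide: hydrogen peroxide attacks the tertiary C7 with inversion (borderline SN2), giving the (6S,7S) β-hydroxy hydroperoxide, while C6 keeps its configuration.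

Step 15
Reactants: 27 macrocyclic (1S,6S,7S,14S)-10-chloro-7-hydroperoxy-6-hydroxy lactone
Product: 28 macrocyclic (1S,6S,7S,10S,14S)-7,10-epidioxy-6-hydroxy lactone (2E,11Z)
Conditions: AgOTf (1.5 equiv), 2,6-di-tert-butyl-4-methylpyridine, 4 Å molecular sieves, CH2Cl2, −40 → 0 °C, dark
Reagents that add atoms: none
Why: Silver-assisted cycloperoxidation (halide abstraction, then hydroperoxide capture): both chloride epimers give the same Z-configured allyl cation, which the C7 hydroperoxide captures at C10 in a 6-exo closure through a chair with the C6 chain and the alkenyl group equatorial, setting C10 (S) and keeping the 11Z olefin; the less hindered peroxy oxygen is expected to outrun the C6 hydroxyl.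

Step 16
Reactants: 28 macrocyclic (1S,6S,7S,10S,14S)-7,10-epidioxy-6-hydroxy lactone
Product: 29 the target (1S,6S,7S,10S,14S)-6-acetoxy-7,10-epidioxy lactone (2E,11Z)
Conditions: Ac2O, pyridine, CH2Cl2, 0 °C → rt
Reagents that add atoms: acetic anhydride, CC(=O)OC(C)=O
Why: Acetylation of the C6 secondary alcohol under weakly basic conditions that should not trigger Kornblum–DeLaMare cleavage of the allylic peroxide.

**Compound list**

1 | (3-bromopropoxy)(tert-butyl)dimethylsilane | BrCCCO[Si](C)(C)C(C)(C)C | starting material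
2 | propyne | CC#C | starting material
3 | methyl vinyl ketone (but-3-en-2-one) | CC(=O)C=C | starting material
4 | {3-[(tert-butyldimethylsilyl)oxy]propyl}magnesium bromide | Br[Mg]CCCO[Si](C)(C)C(C)(C)C | intermediate (not isolated)
5 | {3-[(tert-butyldimethylsilyl)oxy]propyl}copper | [Cu]CCCO[Si](C)(C)C(C)(C)C | intermediate (not isolated)
6 | [(1Z)-5-[(tert-butyldimethylsilyl)oxy]-2-methylpent-1-en-1-yl]copper | [Cu]/C=C(/C)CCCO[Si](C)(C)C(C)(C)C | intermediate (not isolated)
7 | (5Z)-9-[(tert-butyldimethylsilyl)oxy]-6-methyl-2-[(trimethylsilyl)oxy]nona-2,5-diene | CC(O[Si](C)(C)C)=CC/C=C(C)\CCCO[Si](C)(C)C(C)(C)C | intermediate (not isolated)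
8 | (Z)-9-[(tert-butyldimethylsilyl)oxy]-6-methylnon-5-en-2-one | CC(=O)CC/C=C(C)\CCCO[Si](C)(C)C(C)(C)C | intermediate
9 | (2E,6Z)-10-[(tert-butyldimethylsilyl)oxy]-N-methoxy-N,3,7-trimethyldeca-2,6-dienamide | CON(C)C(=O)/C=C(\C)CC/C=C(C)\CCCO[Si](C)(C)C(C)(C)C | intermediate
10 | (2E)-5-[(2S,3R)-3-{3-[(tert-butyldimethylsilyl)oxy]propyl}-3-methyloxiran-2-yl]-N-methoxy-N,3-dimethylpent-2-enamide | CON(C)C(=O)/C=C(\C)CC[C@@H]1O[C@]1(C)CCCO[Si](C)(C)C(C)(C)C | intermediate
11 | (2E)-5-[(2S,3R)-3-{3-[(tert-butyldimethylsilyl)oxy]propyl}-3-methyloxiran-2-yl]-3-methylpent-2-enal | O=C/C=C(\C)CC[C@@H]1O[C@]1(C)CCCO[Si](C)(C)C(C)(C)C | intermediate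
12 | 3-[(tert-butyldimethylsilyl)oxy]propanal | O=CCCO[Si](C)(C)C(C)(C)C | starting material
13 | tert-butyl{[(3Z)-4-iodopent-3-en-1-yl]oxy}dimethylsilane | C/C(I)=C/CCO[Si](C)(C)C(C)(C)C | intermediate
14 | (3Z)-4-iodopent-3-en-1-ol | C/C(I)=C/CCO | intermediate
15 | (3Z)-4-iodopent-3-enal | C/C(I)=C/CC=O | intermediate
16 | methyl propiolate | C#CC(=O)OC | starting material
17 | methyl 2-(diisobutylalumanyl)prop-2-enoate | C=C([Al](CC(C)C)CC(C)C)C(=O)OC | intermediate (not isolated)
18 | diisobutylaluminium alkoxide of methyl (5Z)-3-hydroxy-6-iodo-2-methylidenehept-5-enoate | C/C(I)=C/CC(O[Al](CC(C)C)CC(C)C)C(=C)C(=O)OC | intermediate (not isolated)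
19 | methyl (5Z)-3-(acetyloxy)-6-iodo-2-methylidenehept-5-enoate (racemic) | C/C(I)=C/CC(OC(C)=O)C(=C)C(=O)OC | intermediate
20 | methyl (2E,5Z)-6-iodo-2-[(4,4,5,5-tetramethyl-1,3,2-dioxaborolan-2-yl)methyl]hepta-2,5-dienoate | COC(=O)/C(CB1OC(C)(C)C(C)(C)O1)=C/C/C=C(/C)I | intermediate
21 | methyl (3S,4S,5E)-8-[(2S,3R)-3-{3-[(tert-butyldimethylsilyl)oxy]propyl}-3-methyloxiran-2-yl]-3-[(2Z)-3-iodobut-2-en-1-yl]-6-methyl-2-methylidene-4-[(4,4,5,5-tetramethyl-1,3,2-dioxaborolan-2-yl)oxy]oct-5-enoate | COC(=O)C(=C)[C@H](C/C=C(/C)I)[C@@H](OB1OC(C)(C)C(C)(C)O1)/C=C(\C)CC[C@@H]1O[C@]1(C)CCCO[Si](C)(C)C(C)(C)C | intermediate (not isolated)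
22 | (4S,5S)-5-{(1E)-4-[(2S,3R)-3-{3-[(tert-butyldimethylsilyl)oxy]propyl}-3-methyloxiran-2-yl]-2-methylbut-1-en-1-yl}-4-[(2Z)-3-iodobut-2-en-1-yl]-3-methylideneoxolan-2-one | C=C1C(=O)O[C@@H](/C=C(\C)CC[C@@H]2O[C@]2(C)CCCO[Si](C)(C)C(C)(C)C)[C@H]1C/C=C(/C)I | intermediate (not isolated)
23 | (4S,5S)-5-{(1E)-4-[(2S,3R)-3-(3-hydroxypropyl)-3-methyloxiran-2-yl]-2-methylbut-1-en-1-yl}-4-[(2Z)-3-iodobut-2-en-1-yl]-3-methylideneoxolan-2-one | C=C1C(=O)O[C@@H](/C=C(\C)CC[C@@H]2O[C@]2(C)CCCO)[C@H]1C/C=C(/C)I | intermediate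
24 | (4S,5S)-4-[(2Z)-3-iodobut-2-en-1-yl]-5-{(1E)-2-methyl-4-[(2S,3R)-3-methyl-3-(3-oxopropyl)oxiran-2-yl]but-1-en-1-yl}-3-methylideneoxolan-2-one | C=C1C(=O)O[C@@H](/C=C(\C)CC[C@@H]2O[C@]2(C)CCC=O)[C@H]1C/C=C(/C)I | intermediate
25 | macrocyclic epoxy allylic alcohol: 14-membered carbocycle C1–C14 cis-fused at C1 (S) and C14 (S) to the α-methylene-γ-butyrolactone, 2E olefin (3-Me), (6S,7R) cis-epoxide (7-Me), 10-OH (both epimers), 11Z olefin (11-Me) | C=C1C(=O)O[C@H]2/C=C(\C)CC[C@@H]3O[C@]3(C)CCC(O)/C(C)=C\C[C@@H]12 | intermediate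
26 | as 25 with 10-Cl in place of 10-OH (both epimers) | C=C1C(=O)O[C@H]2/C=C(\C)CC[C@@H]3O[C@]3(C)CCC(Cl)/C(C)=C\C[C@@H]12 | intermediate
27 | as 26 with the epoxide opened: (6S)-OH and (7S)-OOH (7-Me), 10-Cl (both epimers) | C=C1C(=O)O[C@H]2/C=C(\C)CC[C@H](O)[C@@](C)(OO)CCC(Cl)/C(C)=C\C[C@@H]12 | intermediate
28 | (1S,6S,7S,10S,14S)-6-hydroxy compound with the C7–O–O–C10 bridge (1,2-dioxane), 2E,11Z; the deacetyl target | C=C1C(=O)O[C@H]2/C=C(\C)CC[C@H](O)[C@]3(C)CC[C@H](OO3)/C(C)=C\C[C@@H]12 | intermediate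
29 | (1S,6S,7S,10S,14S)-6-acetoxy-7,10-epidioxy cembranolide, 2E,11Z (CNP0238885.1) | C=C1C(=O)O[C@H]2/C=C(\C)CC[C@H](OC(C)=O)[C@]3(C)CC[C@H](OO3)/C(C)=C\C[C@@H]12 | target

**Step count and risks**

Total: 16 steps. Longest linear sequence: 12 steps (12 to 29, steps 5–16); the branch from 1 is 11 steps.

The three steps most likely to fail:

Step 10 (the new step). The electron-poor boronate may react too slowly under phosphoric acid catalysis, the acid may open the epoxide, or the face selectivity may be low. The fallback uses known chemistry and sets out from 15 and 16 (for the allyl partner) and from 11. The aluminium alkoxide 18 is quenched with water instead of Ac2O to give methyl (5Z)-3-hydroxy-6-iodo-2-methylidenehept-5-enoate F1. PBr3 in Et2O at −10 °C converts it with allylic transposition into methyl (2Z,5Z)-2-(bromomethyl)-6-iodohepta-2,5-dienoate F2. An enantioselective chromium-catalysed Barbier-type 2-(alkoxycarbonyl)allylation of 11 with F2 (CrCl2 10 mol %, a chiral 1,8-bis(oxazolinyl)carbazole ligand, Mn, Me3SiCl, i-Pr2NEt, THF) gives the syn trimethylsilyl ether of the hydroxy ester F3. Bu4NF/AcOH then lactonises and desilylates it through 22, and the route is rejoined at 23.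

Step 14. Perhydrolysis inside the macrocycle may suffer transannular attack of an olefin on the activated epoxide, or poor regioselectivity. The fallback sets out from 26 and reverses the order of the two C–O bond formations. AgOTf with ethereal H2O2 at −40 °C replaces the chloride and gives the macrocyclic 10-hydroperoxy epoxide (both C10 epimers) F4. Catalytic camphorsulfonic acid in CH2Cl2 at 0 °C then drives a 6-exo intramolecular opening of the epoxide at C7 with inversion. This gives 28 together with its C10 epimer, which is removed by chromatography; the route is rejoined at 28, bypassing 27 and step 15, at the cost of C10 control.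

Step 15. The C6 hydroxyl may compete with the hydroperoxide for the allyl cation, or the chair preference may give a poor C10 ratio. The fallback sets out from 25 and replaces the stereoconvergent ionisation by a stereospecific displacement. Dess–Martin oxidation gives the macrocyclic (Z)-enone F5. Reduction with (R)-Me-CBS oxazaborolidine and catecholborane gives the single (10S)-alcohol F6. Corey–Kim chlorination with inversion gives the (10R)-chloride F7. Perhydrolysis as in step 14 gives the (10R)-chloro (6S,7S)-hydroxy hydroperoxide F8. Cs2CO3 in DMF at 0 °C deprotonates only the hydroperoxide, which displaces the chloride with inversion, and the route is rejoined at 28.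

Further compounds
F1 | step 10 | methyl (5Z)-3-hydroxy-6-iodo-2-methylidenehept-5-enoate (racemic) | C/C(I)=C/CC(O)C(=C)C(=O)OC
F2 | step 10 | methyl (2Z,5Z)-2-(bromomethyl)-6-iodohepta-2,5-dienoate | COC(=O)/C(CBr)=C/C/C=C(/C)I
F3 | step 10 | methyl (3S,4S,5E)-8-[(2S,3R)-3-{3-[(tert-butyldimethylsilyl)oxy]propyl}-3-methyloxiran-2-yl]-3-[(2Z)-3-iodobut-2-en-1-yl]-6-methyl-2-methylidene-4-[(trimethylsilyl)oxy]oct-5-enoate | COC(=O)C(=C)[C@H](C/C=C(/C)I)[C@@H](O[Si](C)(C)C)/C=C(\C)CC[C@@H]1O[C@]1(C)CCCO[Si](C)(C)C(C)(C)C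
F4 | step 14 | macrocyclic (1S,6S,7R,14S)-6,7-epoxy-10-hydroperoxy lactone, 2E,11Z (both C10 epimers) | C=C1C(=O)O[C@H]2/C=C(\C)CC[C@@H]3O[C@]3(C)CCC(OO)/C(C)=C\C[C@@H]12
F5 | step 15 | macrocyclic (1S,6S,7R,14S)-6,7-epoxy-10-oxo lactone, 2E,11Z | C=C1C(=O)O[C@H]2/C=C(\C)CC[C@@H]3O[C@]3(C)CCC(=O)/C(C)=C\C[C@@H]12
F6 | step 15 | macrocyclic (1S,6S,7R,10S,14S)-6,7-epoxy-10-hydroxy lactone, 2E,11Z | C=C1C(=O)O[C@H]2/C=C(\C)CC[C@@H]3O[C@]3(C)CC[C@H](O)/C(C)=C\C[C@@H]12
F7 | step 15 | macrocyclic (1S,6S,7R,10R,14S)-10-chloro-6,7-epoxy lactone, 2E,11Z | C=C1C(=O)O[C@H]2/C=C(\C)CC[C@@H]3O[C@]3(C)CC[C@@H](Cl)/C(C)=C\C[C@@H]12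
F8 | step 15 | macrocyclic (1S,6S,7S,10R,14S)-10-chloro-7-hydroperoxy-6-hydroxy lactone, 2E,11Z | C=C1C(=O)O[C@H]2/C=C(\C)CC[C@H](O)[C@@](C)(OO)CC[C@@H](Cl)/C(C)=C\C[C@@H]12
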